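**Plan**

- Numbering: ring C1(side chain)–C2–C3=C4(C15H2O)–C5(OH)–C6; chain C7(=C14H2)–C8–C9=C10–C11(OH)(C13H3)–C12H2O.
- Cuts, in retrosynthetic order: the C15–O isobutyrate, C8–C9 (allyl–alkenyl coupling), the ring bond C4–C5, C3=C4 (as the enal alkene of an open chain), and C1–C7.
- Enabling feature: in the cyclohexene ring, oxygenated C15 sits on C4, which is double-bonded to C3 and bonded to carbinol C5. This is the adduct of an enal α-carbon with an aldehyde, and C6–C1–C2 hold both in one chain.
- Forward: a rhodium-catalysed alkenyl addition to a dihydropyranone sets C1, the lactone is unfolded to a hept-2-enedial, the only ring closes in step 7, the C9–C13 boronate is joined at C8, and the second ester goes on last.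
- Stereochemistry: C1 from (R)-BINAP–rhodium face selection; C5 from the proline-directed ring closure, cis to C1; C11 carried unchanged from (R)-2-methylglycidol; the E alkene from a boron–Wittig olefination.

Key step: step 7

Assumption: D-proline with imidazole is taken to give the (S)-carbinol and (R)-BINAP the (R)-lactone, by analogy with the unsubstituted hept-2-enedial and with aryl additions to the same lactone; should either sense be the reverse, the mirror-image catalyst is used and nothing else changes.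

**Route**

Step 1
Reactants: 1 2-bromoprop-2-en-1-ol
Product: 2 (2-bromoprop-2-en-1-yloxy)(tert-butyl)dimethylsilane
Conditions: TBSCl, imidazole, CH2Cl2, 0 °C → rt
Reagents that add atoms: tert-butyldimethylsilyl chloride, CC(C)(C)[Si](C)(C)Cl
Why: Imidazole-promoted silylation of a primary allylic alcohol (silyl ether formation) should be clean, the vinyl bromide being inert.

Step 2
Reactants: 2 (2-bromoprop-2-en-1-yloxy)(tert-butyl)dimethylsilane
Product: 3 2-[3-(tert-butyldimethylsilyloxy)prop-1-en-2-yl]-4,4,5,5-tetramethyl-1,3,2-dioxaborolane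
Conditions: B2pin2, PdCl2(PPh3)2 (3 mol%), PPh3 (6 mol%), KOPh, toluene, 50 °C
Reagents that add atoms: bis(pinacolato)diboron, CC1(C)OB(OC1(C)C)B1OC(C)(C)C(C)(C)O1
Why: Miyaura borylation of a 1-alkenyl bromide (oxidative addition to zerovalent palladium, phenoxide-assisted boryl transfer, reductive elimination) should give the 1,1-disubstituted alkenyl boronate, the silyloxy group being too poor a leaving group for β-elimination.

Step 3
Reactants: 3 2-[3-(tert-butyldimethylsilyloxy)prop-1-en-2-yl]-4,4,5,5-tetramethyl-1,3,2-dioxaborolane; 4 5,6-dihydro-2H-pyran-2-one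
Product: 5 (R)-4-[3-(tert-butyldimethylsilyloxy)prop-1-en-2-yl]tetrahydro-2H-pyran-2-one
Conditions: [RhCl(C2H4)2]2 (2.5 mol%), (R)-BINAP (5.5 mol%), KOH (10 mol%), 1,4-dioxane/H2O 10:1, 60 °C
Reagents that add atoms: none
Why: Hayashi–Miyaura conjugate addition, in which the alkenyl group passes from boron to a hydroxo-rhodium BINAP complex, adds across the enoate C=C and the rhodium enolate is protonated by water, the (R)-ligand shielding one face of the lactone so that the new stereocentre (C4 of 5, the future C1) is expected to be R.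

Step 4
Reactants: 5 (R)-4-[3-(tert-butyldimethylsilyloxy)prop-1-en-2-yl]tetrahydro-2H-pyran-2-one
Product: 6 (4R)-4-[3-(tert-butyldimethylsilyloxy)prop-1-en-2-yl]tetrahydro-2H-pyran-2-ol (anomer mixture)
Conditions: iBu2AlH (1.1 equiv), CH2Cl2, −78 °C; aq. potassium sodium tartrate
Reagents that add atoms: none
Why: Low-temperature iBu2AlH reduction of a δ-lactone stops at the aluminium hemiacetal and gives the lactol on hydrolysis, the stereocentre being β to the carbonyl and untouched.

Step 5
Reactants: 6 (4R)-4-[3-(tert-butyldimethylsilyloxy)prop-1-en-2-yl]tetrahydro-2H-pyran-2-ol; 7 (triphenylphosphoranylidene)acetaldehyde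
Product: 8 (S,E)-5-[3-(tert-butyldimethylsilyloxy)prop-1-en-2-yl]-7-hydroxyhept-2-enal
Conditions: 7 (1.5 equiv), toluene, 80 °C
Reagents that add atoms: none
Why: Wittig reaction of the open hydroxy-aldehyde form of the lactol with a stabilised formyl ylide should give the E-enal, the modest nucleophilicity of the ylide disfavouring a second olefination.

Step 6
Reactants: 8 (S,E)-5-[3-(tert-butyldimethylsilyloxy)prop-1-en-2-yl]-7-hydroxyhept-2-enal
Product: 9 (S,E)-5-[3-(tert-butyldimethylsilyloxy)prop-1-en-2-yl]hept-2-enedial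
Conditions: Dess–Martin periodinane, CH2Cl2, 0 °C → rt
Reagents that add atoms: none
Why: Dess–Martin oxidation converts the primary alcohol into the aldehyde under near-neutral conditions that leave the enal, the silyl ether and the β-stereocentre alone.

Step 7
Reactants: 9 (S,E)-5-[3-(tert-butyldimethylsilyloxy)prop-1-en-2-yl]hept-2-enedial
Product: 10 (4S,6S)-4-[3-(tert-butyldimethylsilyloxy)prop-1-en-2-yl]-6-hydroxycyclohex-1-ene-1-carbaldehyde
Conditions: D-proline (20 mol%), imidazole (20 mol%), MeCN, 0 °C → rt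
Reagents that add atoms: none
Why: D-Proline condenses with the enal to an iminium ion, imidazole adds to its β-carbon, and the enamine so formed attacks the tethered aldehyde through its α-carbon; β-elimination of imidazole and hydrolysis then return both catalysts and leave the hydroxy enal. The closest known reaction type is the amino acid/imidazole co-catalysed intramolecular Morita–Baylis–Hillman cyclisation of hept-2-enedials to 6-hydroxycyclohex-1-enecarbaldehydes. The cyclohexene ring closes in the 6-(enolexo)-exo-trig mode by joining the enal α-carbon to the aldehyde carbon. The new carbinol centre (C6 of 10, C5 of the target) is controlled by the proline carboxylic acid, which hydrogen-bonds the aldehyde oxygen and fixes the face attacked, and by a chair-like transition state with the C4 substituent equatorial, so that the hydroxyl should form cis to it. The step needs chemoselectivity for the enal α-carbon over an enamine of the saturated aldehyde and facial control at the aldehyde: the E alkene allows no other ring of reasonable size, and the resident stereocentre, β to one carbonyl and δ to the other, cannot epimerise and biases the chair.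

Step 8
Reactants: 10 (4S,6S)-4-[3-(tert-butyldimethylsilyloxy)prop-1-en-2-yl]-6-hydroxycyclohex-1-ene-1-carbaldehyde
Product: 11 (1S,5S)-5-[3-(tert-butyldimethylsilyloxy)prop-1-en-2-yl]-2-(hydroxymethyl)cyclohex-2-en-1-ol
Conditions: NaBH4, CeCl3·7H2O, MeOH, −40 °C
Reagents that add atoms: none
Why: Luche reduction delivers hydride 1,2 to the conjugated aldehyde and gives the allylic alcohol without forming or disturbing a stereocentre.

Step 9
Reactants: 11 (1S,5S)-5-[3-(tert-butyldimethylsilyloxy)prop-1-en-2-yl]-2-(hydroxymethyl)cyclohex-2-en-1-ol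
Product: 12 tert-butyl{2-[(7S,8aS)-2,2-dimethyl-6,7,8,8a-tetrahydro-4H-benzo[d][1,3]dioxin-7-yl]prop-2-en-1-yloxy}dimethylsilane (acetonide of 11)
Conditions: Me2C(OMe)2, PPTS (cat.), CH2Cl2, rt
Reagents that add atoms: 2,2-dimethoxypropane, COC(C)(C)OC
Why: Acid-catalysed transacetalisation ties the 1,3-diol into a six-membered isopropylidene acetal, so that only the silyl-protected hydroxyl remains to be addressed.

Step 10
Reactants: 12 acetonide of 11
Product: 13 2-[(7S,8aS)-2,2-dimethyl-6,7,8,8a-tetrahydro-4H-benzo[d][1,3]dioxin-7-yl]prop-2-en-1-ol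
Conditions: Bu4NF, THF, 0 °C
Reagents that add atoms: none
Why: Fluoride-mediated desilylation cleaves the primary silyl ether, the acetonide being stable to fluoride and base.

Step 11
Reactants: 13 2-[(7S,8aS)-2,2-dimethyl-6,7,8,8a-tetrahydro-4H-benzo[d][1,3]dioxin-7-yl]prop-2-en-1-ol
Product: 14 (7S,8aS)-7-(3-bromoprop-1-en-2-yl)-2,2-dimethyl-6,7,8,8a-tetrahydro-4H-benzo[d][1,3]dioxine
Conditions: CBr4, PPh3, 2,6-lutidine, CH2Cl2, 0 °C
Reagents that add atoms: carbon tetrabromide, BrC(Br)(Br)Br
Why: Appel reaction, in which bromide displaces the alkoxyphosphonium group at the primary allylic carbon (direct and allylic attack give the same 2-substituted allyl bromide) while lutidine keeps the medium non-acidic for the acetonide.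

Step 12
Reactants: 15 (R)-2-methylglycidol, [(2R)-2-methyloxiran-2-yl]methanol
Product: 16 (S)-2-methyloxirane-2-carbaldehyde
Conditions: (COCl)2, DMSO, CH2Cl2, −78 °C; Et3N, −78 → 0 °C; careful concentration, used at once
Reagents that add atoms: none
Why: Swern oxidation of the primary alcohol gives an aldehyde with no α-hydrogen, so the quaternary stereocentre cannot racemise, and the epoxide tolerates the cold, base-quenched conditions.

Step 13
Reactants: 16 (S)-2-methyloxirane-2-carbaldehyde
Product: 17 4,4,5,5-tetramethyl-2-{(E)-2-[(R)-2-methyloxiran-2-yl]ethenyl}-1,3,2-dioxaborolane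
Conditions: CH2(Bpin)2, lithium 2,2,6,6-tetramethylpiperidide (from the amine and n-BuLi), THF, 0 °C; then 16, −78 °C → rt
Reagents that add atoms: bis(4,4,5,5-tetramethyl-1,3,2-dioxaborolan-2-yl)methane, CC1(C)OB(CB2OC(C)(C)C(C)(C)O2)OC1(C)C
Why: Boron–Wittig olefination, in which the lithiated geminal diboronate adds to the aldehyde and syn-elimination of a boron–oxygen unit should give the E-alkenyl boronate, favoured by the bulky quaternary substituent, the epoxide being far less electrophilic than the aldehyde at −78 °C.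

Step 14
Reactants: 17 4,4,5,5-tetramethyl-2-{(E)-2-[(R)-2-methyloxiran-2-yl]ethenyl}-1,3,2-dioxaborolane
Product: 18 (R,E)-2-hydroxy-2-methyl-4-(4,4,5,5-tetramethyl-1,3,2-dioxaborolan-2-yl)but-3-en-1-yl 2-methylpropanoate
Conditions: i-PrCO2H (3 equiv), Cs2CO3 (10 mol%), DMF, 70 °C
Reagents that add atoms: isobutyric acid, CC(C)C(=O)O
Why: Carboxylate ring opening of a 2,2-disubstituted epoxide by SN2 attack at the unsubstituted CH2 terminus leaves the C–O bond at the quaternary carbon intact, so the configuration is retained and the C12 ester is installed directly.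

Step 15
Reactants: 14 (7S,8aS)-7-(3-bromoprop-1-en-2-yl)-2,2-dimethyl-6,7,8,8a-tetrahydro-4H-benzo[d][1,3]dioxine; 18 (R,E)-2-hydroxy-2-methyl-4-(4,4,5,5-tetramethyl-1,3,2-dioxaborolan-2-yl)but-3-en-1-yl 2-methylpropanoate
Product: 19 (2R,3E)-6-[(7S,8aS)-2,2-dimethyl-6,7,8,8a-tetrahydro-4H-benzo[d][1,3]dioxin-7-yl]-2-hydroxy-2-methylhepta-3,6-dien-1-yl 2-methylpropanoate
Conditions: Pd(PPh3)4 (5 mol%), K3PO4, THF/H2O 10:1, 45 °C
Reagents that add atoms: none
Why: Suzuki–Miyaura coupling, in which the allyl bromide adds oxidatively to zerovalent palladium, the base-activated boronate transfers its alkenyl group and reductive elimination forms C8–C9 with retention of the E geometry, the 2-substituted allyl unit giving the same product from either terminus and the free hydroxyl and ester being tolerated.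

Step 16
Reactants: 19 (2R,3E)-6-[(7S,8aS)-2,2-dimethyl-6,7,8,8a-tetrahydro-4H-benzo[d][1,3]dioxin-7-yl]-2-hydroxy-2-methylhepta-3,6-dien-1-yl 2-methylpropanoate
Product: 20 (2R,3E)-2-hydroxy-6-[(1S,5S)-5-hydroxy-4-(hydroxymethyl)cyclohex-3-en-1-yl]-2-methylhepta-3,6-dien-1-yl 2-methylpropanoate
Conditions: PPTS (cat.), MeOH, rt
Reagents that add atoms: none
Why: Mild acid-catalysed transacetalisation with methanol releases the 1,3-diol under conditions too weak to ionise the tertiary allylic alcohol or to cleave the isobutyrate.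

Step 17
Reactants: 20 (2R,3E)-2-hydroxy-6-[(1S,5S)-5-hydroxy-4-(hydroxymethyl)cyclohex-3-en-1-yl]-2-methylhepta-3,6-dien-1-yl 2-methylpropanoate
Product: 21 (2R,3E)-2-hydroxy-6-[(1S,5S)-5-hydroxy-4-[(2-methylpropanoyloxy)methyl]cyclohex-3-en-1-yl]-2-methylhepta-3,6-dien-1-yl 2-methylpropanoate (CNP0599657.1)
Conditions: i-PrCOCl (1.1 equiv), 2,4,6-collidine, CH2Cl2, −78 → −40 °C
Reagents that add atoms: isobutyryl chloride, CC(C)C(Cl)=O
Why: Kinetically controlled acylation with an α-branched acid chloride and a hindered pyridine base at low temperature should select the unhindered primary allylic hydroxyl over the secondary allylic and the tertiary hydroxyl.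

**Compound list**

1 | 2-bromoprop-2-en-1-ol | C=C(Br)CO | starting material
2 | (2-bromoprop-2-en-1-yloxy)(tert-butyl)dimethylsilane | C=C(Br)CO[Si](C)(C)C(C)(C)C | intermediate
3 | 2-[3-(tert-butyldimethylsilyloxy)prop-1-en-2-yl]-4,4,5,5-tetramethyl-1,3,2-dioxaborolane | C=C(CO[Si](C)(C)C(C)(C)C)B1OC(C)(C)C(C)(C)O1 | intermediate
4 | 5,6-dihydro-2H-pyran-2-one | O=C1C=CCCO1 | starting material
5 | (R)-4-[3-(tert-butyldimethylsilyloxy)prop-1-en-2-yl]tetrahydro-2H-pyran-2-one | C=C(CO[Si](C)(C)C(C)(C)C)[C@@H]1CCOC(=O)C1 | intermediate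
6 | (4R)-4-[3-(tert-butyldimethylsilyloxy)prop-1-en-2-yl]tetrahydro-2H-pyran-2-ol (anomer mixture) | C=C(CO[Si](C)(C)C(C)(C)C)[C@@H]1CCOC(O)C1 | intermediate
7 | (triphenylphosphoranylidene)acetaldehyde | O=CC=P(c1ccccc1)(c1ccccc1)c1ccccc1 | starting material
8 | (S,E)-5-[3-(tert-butyldimethylsilyloxy)prop-1-en-2-yl]-7-hydroxyhept-2-enal | C=C(CO[Si](C)(C)C(C)(C)C)[C@H](CCO)C/C=C/C=O | intermediate
9 | (S,E)-5-[3-(tert-butyldimethylsilyloxy)prop-1-en-2-yl]hept-2-enedial | C=C(CO[Si](C)(C)C(C)(C)C)[C@H](CC=O)C/C=C/C=O | intermediate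
10 | (4S,6S)-4-[3-(tert-butyldimethylsilyloxy)prop-1-en-2-yl]-6-hydroxycyclohex-1-ene-1-carbaldehyde | C=C(CO[Si](C)(C)C(C)(C)C)[C@H]1CC=C(C=O)[C@@H](O)C1 | intermediate
11 | (1S,5S)-5-[3-(tert-butyldimethylsilyloxy)prop-1-en-2-yl]-2-(hydroxymethyl)cyclohex-2-en-1-ol | C=C(CO[Si](C)(C)C(C)(C)C)[C@H]1CC=C(CO)[C@@H](O)C1 | intermediate
12 | tert-butyl{2-[(7S,8aS)-2,2-dimethyl-6,7,8,8a-tetrahydro-4H-benzo[d][1,3]dioxin-7-yl]prop-2-en-1-yloxy}dimethylsilane | C=C(CO[Si](C)(C)C(C)(C)C)[C@H]1CC=C2COC(C)(C)O[C@H]2C1 | intermediate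
13 | 2-[(7S,8aS)-2,2-dimethyl-6,7,8,8a-tetrahydro-4H-benzo[d][1,3]dioxin-7-yl]prop-2-en-1-ol | C=C(CO)[C@H]1CC=C2COC(C)(C)O[C@H]2C1 | intermediate
14 | (7S,8aS)-7-(3-bromoprop-1-en-2-yl)-2,2-dimethyl-6,7,8,8a-tetrahydro-4H-benzo[d][1,3]dioxine | C=C(CBr)[C@H]1CC=C2COC(C)(C)O[C@H]2C1 | intermediate
15 | (R)-2-methylglycidol, [(2R)-2-methyloxiran-2-yl]methanol | C[C@@]1(CO)CO1 | starting material
16 | (S)-2-methyloxirane-2-carbaldehyde | C[C@@]1(C=O)CO1 | intermediate
17 | 4,4,5,5-tetramethyl-2-{(E)-2-[(R)-2-methyloxiran-2-yl]ethenyl}-1,3,2-dioxaborolane | C[C@@]1(/C=C/B2OC(C)(C)C(C)(C)O2)CO1 | intermediate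
18 | (R,E)-2-hydroxy-2-methyl-4-(4,4,5,5-tetramethyl-1,3,2-dioxaborolan-2-yl)but-3-en-1-yl 2-methylpropanoate | CC1(C)OB(/C=C/[C@@](C)(O)COC(=O)C(C)C)OC1(C)C | intermediate
19 | (2R,3E)-6-[(7S,8aS)-2,2-dimethyl-6,7,8,8a-tetrahydro-4H-benzo[d][1,3]dioxin-7-yl]-2-hydroxy-2-methylhepta-3,6-dien-1-yl 2-methylpropanoate | C=C(C/C=C/[C@@](C)(O)COC(=O)C(C)C)[C@H]1CC=C2COC(C)(C)O[C@H]2C1 | intermediate
20 | (2R,3E)-2-hydroxy-6-[(1S,5S)-5-hydroxy-4-(hydroxymethyl)cyclohex-3-en-1-yl]-2-methylhepta-3,6-dien-1-yl 2-methylpropanoate | C=C(C/C=C/[C@@](C)(O)COC(=O)C(C)C)[C@H]1CC=C(CO)[C@@H](O)C1 | intermediate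
21 | (2R,3E)-2-hydroxy-6-[(1S,5S)-5-hydroxy-4-[(2-methylpropanoyloxy)methyl]cyclohex-3-en-1-yl]-2-methylhepta-3,6-dien-1-yl 2-methylpropanoate (CNP0599657.1) | C=C(C/C=C/[C@@](C)(O)COC(=O)C(C)C)[C@H]1CC=C(COC(=O)C(C)C)[C@@H](O)C1 | target

**Count and risks**

Total steps: 17 (14 in the main line, 3 for the side-chain boronate). Longest linear sequence: 14 steps (1 → 21 through steps 1–11 and 15–17).

Step 7. What may go wrong: facial control at the aldehyde during the aldol ring closure may be weak or mismatched between the proline and the resident substituent, so that the carbinol forms as an epimer mixture, and retro-aldol reaction may erode it further on long reaction times. The fallback moves stereocontrol from the ring closure to a ketone reduction; it sets out from 9 and returns at 11. Cyclisation of 9 with an achiral amine pair (pyrrolidine/AcOH, imidazole) gives the hydroxy enal as a carbinol epimer mixture, (4S,6RS)-4-[3-(tert-butyldimethylsilyloxy)prop-1-en-2-yl]-6-hydroxycyclohex-1-ene-1-carbaldehyde F1. NaBH4/CeCl3·7H2O then gives the diol mixture (1RS,5S)-5-[3-(tert-butyldimethylsilyloxy)prop-1-en-2-yl]-2-(hydroxymethyl)cyclohex-2-en-1-ol F2. AcCl/2,4,6-collidine at −78 °C acetylates the primary hydroxyl to [(4S,6RS)-4-[3-(tert-butyldimethylsilyloxy)prop-1-en-2-yl]-6-hydroxycyclohex-1-en-1-yl]methyl acetate F3, and MnO2 oxidises the secondary allylic alcohol to the enone [(S)-4-[3-(tert-butyldimethylsilyloxy)prop-1-en-2-yl]-6-oxocyclohex-1-en-1-yl]methyl acetate F4. Luche reduction of this 5-substituted 2-alkylcyclohex-2-enone by axial hydride delivery, as in the conversion of carvone into cis-carveol, should give [(4S,6S)-4-[3-(tert-butyldimethylsilyloxy)prop-1-en-2-yl]-6-hydroxycyclohex-1-en-1-yl]methyl acetate F5. K2CO3/MeOH removes the acetate and arrives at 11.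

Step 5. What may go wrong: the hydroxyl freed on olefination may add back to the new enal (6-exo oxa-Michael closure to a tetrahydropyran), or the product enal may be olefinated a second time. The fallback builds the enal by cross-metathesis after the alcohol has been oxidised, so that no hydroxy enal is ever present; it sets out from 6 and returns at 9. Methylenation of 6 with Ph3P=CH2 (from Ph3PCH3Br and KOtBu, THF) gives (S)-3-[3-(tert-butyldimethylsilyloxy)prop-1-en-2-yl]hex-5-en-1-ol F6. Dess–Martin oxidation gives (S)-3-[3-(tert-butyldimethylsilyloxy)prop-1-en-2-yl]hex-5-enal F7. Cross-metathesis of its vinyl group with (E)-but-2-enal and the second-generation Hoveyda–Grubbs catalyst (CH2Cl2, 40 °C) should give 9, the 1,1-disubstituted alkene being too hindered to take part.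

Step 15. What may go wrong: transfer of the alkenyl group from the hydroxyl-bearing pinacol boronate may be slow, so that the π-allyl palladium intermediate decays by β-hydride elimination or the allyl bromide is hydrolysed. The fallback reverses the polarity (allylzinc plus alkenyl iodide, Negishi coupling); it sets out from 16 and 14 and returns at 20. Takai olefination of 16 (CrCl2, CHI3, THF) gives (R)-2-[(E)-2-iodoethenyl]-2-methyloxirane F8. Isobutyric acid with catalytic Cs2CO3 opens it to (R,E)-2-hydroxy-4-iodo-2-methylbut-3-en-1-yl 2-methylpropanoate F9, and Et3SiOTf/2,6-lutidine gives (R,E)-4-iodo-2-methyl-2-(triethylsilyloxy)but-3-en-1-yl 2-methylpropanoate F10. Bromide 14 is converted with Zn dust and LiCl in THF into bromo{2-[(7S,8aS)-2,2-dimethyl-6,7,8,8a-tetrahydro-4H-benzo[d][1,3]dioxin-7-yl]prop-2-en-1-yl}zinc F11. Coupling of this with the iodide under Pd(PPh3)4 should give (2R,3E)-6-[(7S,8aS)-2,2-dimethyl-6,7,8,8a-tetrahydro-4H-benzo[d][1,3]dioxin-7-yl]-2-methyl-2-(triethylsilyloxy)hepta-3,6-dien-1-yl 2-methylpropanoate F12. AcOH/THF/H2O then removes the acetonide and the silyl ether together and arrives at 20.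

**Further compounds**

F1 | step 7 | (4S,6RS)-4-[3-(tert-butyldimethylsilyloxy)prop-1-en-2-yl]-6-hydroxycyclohex-1-ene-1-carbaldehyde | C=C(CO[Si](C)(C)C(C)(C)C)[C@H]1CC=C(C=O)C(O)C1
F2 | step 7 | (1RS,5S)-5-[3-(tert-butyldimethylsilyloxy)prop-1-en-2-yl]-2-(hydroxymethyl)cyclohex-2-en-1-ol | C=C(CO[Si](C)(C)C(C)(C)C)[C@H]1CC=C(CO)C(O)C1
F3 | step 7 | [(4S,6RS)-4-[3-(tert-butyldimethylsilyloxy)prop-1-en-2-yl]-6-hydroxycyclohex-1-en-1-yl]methyl acetate | C=C(CO[Si](C)(C)C(C)(C)C)[C@H]1CC=C(COC(C)=O)C(O)C1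
F4 | step 7 | [(S)-4-[3-(tert-butyldimethylsilyloxy)prop-1-en-2-yl]-6-oxocyclohex-1-en-1-yl]methyl acetate | C=C(CO[Si](C)(C)C(C)(C)C)[C@H]1CC=C(COC(C)=O)C(=O)C1
F5 | step 7 | [(4S,6S)-4-[3-(tert-butyldimethylsilyloxy)prop-1-en-2-yl]-6-hydroxycyclohex-1-en-1-yl]methyl acetate | C=C(CO[Si](C)(C)C(C)(C)C)[C@H]1CC=C(COC(C)=O)[C@@H](O)C1
F6 | step 5 | (S)-3-[3-(tert-butyldimethylsilyloxy)prop-1-en-2-yl]hex-5-en-1-ol | C=C(CO[Si](C)(C)C(C)(C)C)[C@H](CCO)CC=C
F7 | step 5 | (S)-3-[3-(tert-butyldimethylsilyloxy)prop-1-en-2-yl]hex-5-enal | C=C(CO[Si](C)(C)C(C)(C)C)[C@H](CC=O)CC=C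
F8 | step 15 | (R)-2-[(E)-2-iodoethenyl]-2-methyloxirane | C[C@@]1(/C=C/I)CO1
F9 | step 15 | (R,E)-2-hydroxy-4-iodo-2-methylbut-3-en-1-yl 2-methylpropanoate | I/C=C/[C@@](C)(O)COC(=O)C(C)C
F10 | step 15 | (R,E)-4-iodo-2-methyl-2-(triethylsilyloxy)but-3-en-1-yl 2-methylpropanoate | I/C=C/[C@@](C)(O[Si](CC)(CC)CC)COC(=O)C(C)C
F11 | step 15 | bromo{2-[(7S,8aS)-2,2-dimethyl-6,7,8,8a-tetrahydro-4H-benzo[d][1,3]dioxin-7-yl]prop-2-en-1-yl}zinc | C=C(C[Zn]Br)[C@H]1CC=C2COC(C)(C)O[C@H]2C1
F12 | step 15 | (2R,3E)-6-[(7S,8aS)-2,2-dimethyl-6,7,8,8a-tetrahydro-4H-benzo[d][1,3]dioxin-7-yl]-2-methyl-2-(triethylsilyloxy)hepta-3,6-dien-1-yl 2-methylpropanoate | C=C(C/C=C/[C@@](C)(O[Si](CC)(CC)CC)COC(=O)C(C)C)[C@H]1CC=C2COC(C)(C)O[C@H]2C1
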